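**Plan**
- Retrosynthesis: the chain-side C=O of the quinone is taken back to an aryl C–H (phenol 26). The two ring bonds flanking the CH=C(OMe) pair are then cut, giving methoxyacetylene 21 and cyclobutenone 18. The ring–CH2 bond of 18 is cut to an allyl metal plus a 3-ethoxycyclobutenone, and the C30 chain is cut at C12–C13 into two farnesyl units.
- Enabling feature: in the quinone ring the CH=C(OMe) pair lies between the two carbonyl carbons, and the other four ring atoms (C=O, C–CH3, C–hexaprenyl, C=O) are contiguous. Joining the two ends of that four-atom unit (para in the target, so this bond is absent there) gives a cyclobutenone. A polarized alkyne inserts into this temporary bond with fixed orientation, because one end is a ketone carbon and the other is carried as a vinylic C–H.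
- Forward order: C30 chain (steps 1–6), four-membered ring (7, 8), alkyne (9), six-membered ring (10), oxidation to the quinone (11).
- Stereochemistry: the target has no stereocentre. Four of its five E double bonds come from (2E,6E)-farnesyl building blocks, the fifth from E-selective SeO2 oxidation, and every later chain operation retains geometry.

Key step: step 10

Remark: the target is achiral, so the task is read as making the single all-E isomer. "Hexaprenyl" below means (2E,6E,10E,14E,18E)-3,7,11,15,19,23-hexamethyltetracosa-2,6,10,14,18,22-hexaen-1-yl. (2E,6E)-Farnesyl bromide and acetate are taken as commercial, and methoxyacetylene is prepared (step 9).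

**Route**

Step 1
Reactants: 1 (2E,6E)-farnesyl bromide; 2 sodium p-toluenesulfinate
Product: 3 (2E,6E)-farnesyl p-tolyl sulfone
Conditions: DMF, rt
Reagents that add atoms: none
Why: SN2 S-alkylation of the soft sulfinate sulfur at the primary allylic bromide (sulfone synthesis) should proceed without allylic transposition, so both E double bonds are carried over unchanged.

Step 2
Reactants: 4 (2E,6E)-farnesyl acetate
Product: 5 (2E,6E,10E)-12-hydroxy-3,7,11-trimethyldodeca-2,6,10-trien-1-yl acetate
Conditions: SeO2 (cat.), t-BuOOH, salicylic acid (cat.), CH2Cl2, 0 °C to rt, stopped at partial conversion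
Reagents that add atoms: tert-butyl hydroperoxide, CC(C)(C)OO (stoichiometric oxygen source, relayed through catalytic selenium dioxide, O=[Se]=O)
Why: Catalytic SeO2/t-BuOOH allylic oxidation (ene reaction, then [2,3]-sigmatropic shift) should attack the terminal, most electron-rich trisubstituted alkene at its E methyl group and give the 10E allylic alcohol, the 2,3-alkene being deactivated by the allylic acetate.

Step 3
Reactants: 5 (2E,6E,10E)-12-hydroxyfarnesyl acetate
Product: 6 (2E,6E,10E)-12-bromo-3,7,11-trimethyldodeca-2,6,10-trien-1-yl acetate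
Conditions: CBr4, PPh3, CH2Cl2, 0 °C
Reagents that add atoms: carbon tetrabromide, BrC(Br)(Br)Br
Why: Appel reaction, in which bromide displaces the oxyphosphonium group by SN2 at the primary allylic carbon, should give the bromide without transposition or loss of the 10E geometry, and the acetate is inert.

Step 4
Reactants: 3 (2E,6E)-farnesyl p-tolyl sulfone; 6 (2E,6E,10E)-12-bromofarnesyl acetate
Product: 9 (2E,6E,10E,14E,18E)-3,7,11,15,19,23-hexamethyl-13-(p-tolylsulfonyl)tetracosa-2,6,10,14,18,22-hexaen-1-ol (racemic at C13), via lithiated sulfone 7 (not isolated), via acetoxy sulfone 8 (not isolated)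
Conditions: 3, n-BuLi, THF–DMPU, –78 °C; 6, –78 to –20 °C; then MeOH, K2CO3 (cat.), rt
Reagents that add atoms: none
Why: Allyl sulfone alkylation (Julia-type C–C coupling), in which the α-sulfonyl allyl carbanion reacts at its α carbon with the primary allylic bromide faster than with the acetate at –78 °C, should join the two C15 units head to tail with all five E double bonds in place (the new sulfone-bearing centre is racemic and is removed in step 5), and base-catalysed transesterification then frees the alcohol.

Step 5
Reactants: 9 hydroxy sulfone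
Product: 10 all-E-hexaprenol, (2E,6E,10E,14E,18E)-3,7,11,15,19,23-hexamethyltetracosa-2,6,10,14,18,22-hexaen-1-ol
Conditions: Pd(dppp)Cl2 (cat.), LiBHEt3, THF, 0 °C
Reagents that add atoms: none
Why: Pd-catalysed reductive desulfonylation, in which Pd(0) ionizes the allylic sulfone to a π-allyl complex and hydride is delivered to the less substituted terminus, should leave the 14,15 double bond in place and E.

Step 6
Reactants: 10 all-E-hexaprenol
Product: 11 all-E-hexaprenyl chloride
Conditions: NCS, Me2S, CH2Cl2, –40 to 0 °C
Reagents that add atoms: N-chlorosuccinimide, ClN1C(=O)CCC1=O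
Why: Corey–Kim chlorination, in which the alkoxysulfonium salt collapses by SN2 attack of chloride at the primary allylic carbon, is a standard way to turn polyprenols into chlorides without allylic transposition or E/Z scrambling.

Step 7
Reactants: 12 propionyl chloride; 13 ethoxyacetylene
Product: 15 3-ethoxy-4-methylcyclobut-2-en-1-one (racemic), via methylketene 14 (not isolated)
Conditions: Et3N, Et2O, 0 °C to rt, slow addition of 12 to excess 13
Reagents that add atoms: none
Why: Ketene–ynol ether [2+2] cycloaddition, in which the nucleophilic CH terminus of ethoxyacetylene bonds to the ketene carbonyl carbon, should place the ethoxy group at C3 and the methyl group at C4 (a racemic centre that is erased in step 10).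

Step 8
Reactants: 11 all-E-hexaprenyl chloride; 15 3-ethoxy-4-methylcyclobut-2-en-1-one
Product: 18 3-(all-E-hexaprenyl)-4-methylcyclobut-2-en-1-one (racemic), via hexaprenylbarium chloride 16 (not isolated), via tertiary carbinol 17 (not isolated)
Conditions: activated Ba (BaI2, lithium biphenylide, THF, rt); 11, –78 °C; 15, –78 °C; then 1 M HCl, Et2O, 0 °C, short contact
Reagents that add atoms: water, O (its oxygen becomes the carbonyl oxygen in the acid-mediated transposition)
Why: Allylbarium reagents add to carbonyl groups through the α carbon with retention of double-bond geometry, so 1,2-addition to the vinylogous ester should give the linear 2E adduct, and dilute acid then effects the Stork–Danheiser 1,3-carbonyl transposition (ionization to the ethoxy-stabilized allyl cation, hydration, loss of ethanol) to the 3-substituted cyclobutenone.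

Step 9
Reactants: 19 chloroacetaldehyde dimethyl acetal
Product: 21 methoxyacetylene, via sodium methoxyacetylide 20 (not isolated)
Conditions: NaNH2 (3 equiv), liquid NH3, –33 °C; NH3 evaporated; sat. aq. NaCl, –20 °C; distilled (bp about 23 °C) into cold toluene
Reagents that add atoms: none
Why: Twofold base-induced β-elimination (HCl, then methanol) from the chloroacetal gives the sodium acetylide, which is protonated on aqueous quench; methoxyacetylene has no β-hydrogen on its alkyl group and so cannot fragment by a retro-ene path when heated in step 10.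

Step 10
Reactants: 18 3-(all-E-hexaprenyl)-4-methylcyclobut-2-en-1-one; 21 methoxyacetylene
Product: 26 3-(all-E-hexaprenyl)-5-methoxy-2-methylphenol, via vinylketene 22 (not isolated), via vinylcyclobutenone 23 (not isolated), via dienylketene 24 (not isolated), via cyclohexadienone 25 (not isolated)
Conditions: 21 (excess), toluene, BHT (trace), sealed tube, 80 °C, then 110 °C
Reagents that add atoms: none
Why: Danheiser benzannulation: thermal 4π-electrocyclic opening of 18 breaks the bond between its carbonyl carbon and C4 to give vinylketene 22, whose electrophilic carbonyl carbon is attacked by the nucleophilic unsubstituted carbon of the ynol ether in a regiospecific [2+2] cycloaddition to 23, which forms the bond from the ketene carbonyl carbon to the alkyne CH and the bond from the former C2 to the alkyne C–OMe. A second 4π opening cleaves the old C1–C2 bond for good and gives dienylketene 24, which closes the six-membered ring by thermal disrotatory 6π-electrocyclization (re-forming C1–C4) to cyclohexadienone 25, and this tautomerizes to the phenol. The closest known reaction type is the benzannulation of cyclobutenones with alkoxyacetylenes to resorcinol monoethers. No stereocentre is created in the product: the racemic centres of 18, 23 and 25 are erased on aromatization, and the chain double bonds should not be affected at 80–110 °C. The step needs one orientation of alkyne insertion (OMe carbon next to the chain-bearing carbon, CH next to the carbonyl that has the methyl-bearing neighbour), and the ketene/ynol ether polarity secures it. It also needs the ketene to react with the alkyne and not with the six chain alkenes, which the far higher ketenophilicity of the ynol ether, used in excess, secures.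

Step 11
Reactants: 26 3-(all-E-hexaprenyl)-5-methoxy-2-methylphenol
Product: 27 2-methoxy-5-methyl-6-(all-E-hexaprenyl)-1,4-benzoquinone (target; also named 2-hexaprenyl-3-methyl-6-methoxy-1,4-benzoquinone)
Conditions: (KSO3)2NO, aq. KH2PO4, Aliquat 336 (cat.), CH2Cl2–H2O, rt
Reagents that add atoms: potassium nitrosodisulfonate (Fremy's salt), [K+].[K+].[O]N(S(=O)(=O)[O-])S(=O)(=O)[O-]
Why: Teuber oxidation, in which the nitroxyl radical forms the phenoxyl radical, a second equivalent adds at the free para carbon and loss of imidodisulfonate gives the p-quinone, should favour para attack over the single free ortho position as in related 3-methoxy-5-alkylphenols, while the isolated trisubstituted alkenes are inert to this reagent.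

**Compound list**

1 | (2E,6E)-farnesyl bromide | BrC/C=C(\C)CC/C=C(\C)CCC=C(C)C | starting material
2 | sodium p-toluenesulfinate | [Na+].[O-]S(=O)c1ccc(C)cc1 | starting material
3 | (2E,6E)-farnesyl p-tolyl sulfone | Cc1ccc(cc1)S(=O)(=O)C/C=C(\C)CC/C=C(\C)CCC=C(C)C | intermediate
4 | (2E,6E)-farnesyl acetate | CC(=O)OC/C=C(\C)CC/C=C(\C)CCC=C(C)C | starting material
5 | (2E,6E,10E)-12-hydroxy-3,7,11-trimethyldodeca-2,6,10-trien-1-yl acetate | CC(=O)OC/C=C(\C)CC/C=C(\C)CC/C=C(\C)CO | intermediate
6 | (2E,6E,10E)-12-bromo-3,7,11-trimethyldodeca-2,6,10-trien-1-yl acetate | CC(=O)OC/C=C(\C)CC/C=C(\C)CC/C=C(\C)CBr | intermediate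
7 | α-lithio derivative of sulfone 3 | [Li]C(/C=C(\C)CC/C=C(\C)CCC=C(C)C)S(=O)(=O)c1ccc(C)cc1 | intermediate
8 | (2E,6E,10E,14E,18E)-3,7,11,15,19,23-hexamethyl-13-(p-tolylsulfonyl)tetracosa-2,6,10,14,18,22-hexaen-1-yl acetate (racemic) | CC(=O)OC/C=C(\C)CC/C=C(\C)CC/C=C(\C)CC(/C=C(\C)CC/C=C(\C)CCC=C(C)C)S(=O)(=O)c1ccc(C)cc1 | intermediate
9 | (2E,6E,10E,14E,18E)-3,7,11,15,19,23-hexamethyl-13-(p-tolylsulfonyl)tetracosa-2,6,10,14,18,22-hexaen-1-ol (racemic) | OC/C=C(\C)CC/C=C(\C)CC/C=C(\C)CC(/C=C(\C)CC/C=C(\C)CCC=C(C)C)S(=O)(=O)c1ccc(C)cc1 | intermediate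
10 | all-E-hexaprenol | OC/C=C(\C)CC/C=C(\C)CC/C=C(\C)CC/C=C(\C)CC/C=C(\C)CCC=C(C)C | intermediate
11 | all-E-hexaprenyl chloride | ClC/C=C(\C)CC/C=C(\C)CC/C=C(\C)CC/C=C(\C)CC/C=C(\C)CCC=C(C)C | intermediate
12 | propionyl chloride | CCC(=O)Cl | starting material
13 | ethoxyacetylene | CCOC#C | starting material
14 | methylketene | CC=C=O | intermediate
15 | 3-ethoxy-4-methylcyclobut-2-en-1-one (racemic) | CCOC1=CC(=O)C1C | intermediate
16 | all-E-hexaprenylbarium chloride | Cl[Ba]C/C=C(\C)CC/C=C(\C)CC/C=C(\C)CC/C=C(\C)CC/C=C(\C)CCC=C(C)C | intermediate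
17 | 3-ethoxy-1-(all-E-hexaprenyl)-4-methylcyclobut-2-en-1-ol (racemic, diastereomer mixture) | CCOC1=CC(O)(C/C=C(\C)CC/C=C(\C)CC/C=C(\C)CC/C=C(\C)CC/C=C(\C)CCC=C(C)C)C1C | intermediate
18 | 3-(all-E-hexaprenyl)-4-methylcyclobut-2-en-1-one (racemic) | CC1C(=O)C=C1C/C=C(\C)CC/C=C(\C)CC/C=C(\C)CC/C=C(\C)CC/C=C(\C)CCC=C(C)C | intermediate
19 | chloroacetaldehyde dimethyl acetal | COC(CCl)OC | starting material
20 | sodium methoxyacetylide | [Na+].[C-]#COC | intermediate
21 | methoxyacetylene | C#COC | intermediate
22 | (3E)-3-(all-E-hexaprenyl)penta-1,3-dien-1-one (vinylketene) | O=C=C/C(C/C=C(\C)CC/C=C(\C)CC/C=C(\C)CC/C=C(\C)CC/C=C(\C)CCC=C(C)C)=C/C | intermediate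
23 | 3-methoxy-4-[(E)-1-(all-E-hexaprenyl)prop-1-en-1-yl]cyclobut-2-en-1-one (racemic) | COC1=CC(=O)C1/C(C/C=C(\C)CC/C=C(\C)CC/C=C(\C)CC/C=C(\C)CC/C=C(\C)CCC=C(C)C)=C/C | intermediate
24 | (3E,5E)-5-(all-E-hexaprenyl)-3-methoxyhepta-1,3,5-trien-1-one (dienylketene) | O=C=C/C(OC)=C\C(C/C=C(\C)CC/C=C(\C)CC/C=C(\C)CC/C=C(\C)CC/C=C(\C)CCC=C(C)C)=C\C | intermediate
25 | 5-(all-E-hexaprenyl)-3-methoxy-6-methylcyclohexa-2,4-dien-1-one (racemic) | COC1=CC(=O)C(C)C(C/C=C(\C)CC/C=C(\C)CC/C=C(\C)CC/C=C(\C)CC/C=C(\C)CCC=C(C)C)=C1 | intermediate
26 | 3-(all-E-hexaprenyl)-5-methoxy-2-methylphenol | COc1cc(O)c(C)c(C/C=C(\C)CC/C=C(\C)CC/C=C(\C)CC/C=C(\C)CC/C=C(\C)CCC=C(C)C)c1 | intermediate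
27 | 2-methoxy-5-methyl-6-(all-E-hexaprenyl)-1,4-benzoquinone | COC1=CC(=O)C(C)=C(C/C=C(\C)CC/C=C(\C)CC/C=C(\C)CC/C=C(\C)CC/C=C(\C)CCC=C(C)C)C1=O | target

**Step count and risks**

Total steps: 11. Longest linear sequence: 8 steps (4 → 5 → 6 → 9 → 10 → 11 → 18 → 26 → 27).

Steps most likely to fail:

1. Step 8. The allyl metal may react through its γ carbon and give the branched adduct, it may lose the 2E geometry by allyl-metal equilibration, or the chain double bond next to the ring may migrate into conjugation with the enone during the acid-mediated transposition. The fallback sets out from 11 and comes back at 26. Chloride 11 and sulfinate 2 in DMF should give hexaprenyl p-tolyl sulfone F1. Its α-lithio derivative (n-BuLi, THF, –78 °C) reacts only at the α carbon and is added 1,2 to 15. Cold dilute acid then gives 4-methyl-3-[1-(p-tolylsulfonyl)hexaprenyl]cyclobut-2-en-1-one F2. F2 is taken through the benzannulation with 21 under the conditions of step 10 to 5-methoxy-2-methyl-3-[1-(p-tolylsulfonyl)hexaprenyl]phenol F3. Pd(dppp)Cl2/LiBHEt3 removes the sulfone as in step 5 and gives 26.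

2. Step 10. The volatile ynol ether may polymerize or escape before it captures the vinylketene, and the ketene may then dimerize or acylate the phenol already formed. The fallback sets out from 11 and comes back at 27. Chloride 11 and Bu3SnLi (THF, –78 °C) should give tributyl(hexaprenyl)stannane F4. Commercial 2-methoxy-5-methylphenol is oxidized with Fremy's salt to 2-methoxy-5-methyl-1,4-benzoquinone F5. BF3·OEt2-mediated allylstannane–quinone coupling of F4 and F5 (CH2Cl2, –78 °C) should place the chain on the free position next to the methyl group and give 2-hexaprenyl-6-methoxy-3-methylbenzene-1,4-diol F6. Ag2O then oxidizes F6 to 27.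

3. Step 7. Methylketene may dimerize faster than it is captured, and the product may be acylated further by ketene. The fallback sets out from 13 and comes back at 15. 2-Chloropropionyl chloride and Et3N generate chloro(methyl)ketene, which is longer-lived and more electrophilic, and its [2+2] cycloaddition with 13 should give 4-chloro-3-ethoxy-4-methylcyclobut-2-en-1-one F7. F7 has no acidic ring hydrogen and cannot be acylated further. Reductive dechlorination (Zn, AcOH–TMEDA, EtOH) then gives 15.

**Further compounds**

F1 | step 8 | all-E-hexaprenyl p-tolyl sulfone | Cc1ccc(cc1)S(=O)(=O)C/C=C(\C)CC/C=C(\C)CC/C=C(\C)CC/C=C(\C)CC/C=C(\C)CCC=C(C)C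
F2 | step 8 | 4-methyl-3-[1-(p-tolylsulfonyl)-all-E-hexaprenyl]cyclobut-2-en-1-one (diastereomer mixture) | CC1C(=O)C=C1C(/C=C(\C)CC/C=C(\C)CC/C=C(\C)CC/C=C(\C)CC/C=C(\C)CCC=C(C)C)S(=O)(=O)c1ccc(C)cc1
F3 | step 8 | 5-methoxy-2-methyl-3-[1-(p-tolylsulfonyl)-all-E-hexaprenyl]phenol (racemic) | COc1cc(O)c(C)c(c1)C(/C=C(\C)CC/C=C(\C)CC/C=C(\C)CC/C=C(\C)CC/C=C(\C)CCC=C(C)C)S(=O)(=O)c1ccc(C)cc1
F4 | step 10 | tributyl(all-E-hexaprenyl)stannane | CCCC[Sn](CCCC)(CCCC)C/C=C(\C)CC/C=C(\C)CC/C=C(\C)CC/C=C(\C)CC/C=C(\C)CCC=C(C)C
F5 | step 10 | 2-methoxy-5-methyl-1,4-benzoquinone | COC1=CC(=O)C(C)=CC1=O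
F6 | step 10 | 2-(all-E-hexaprenyl)-6-methoxy-3-methylbenzene-1,4-diol | COc1cc(O)c(C)c(C/C=C(\C)CC/C=C(\C)CC/C=C(\C)CC/C=C(\C)CC/C=C(\C)CCC=C(C)C)c1O
F7 | step 7 | 4-chloro-3-ethoxy-4-methylcyclobut-2-en-1-one (racemic) | CCOC1=CC(=O)C1(C)Cl
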